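The runs come from a simulation on assumed constants, noise included.

You have no constants for Z, E, G and X (the catalyst), but you have the earlier closed-flask runs, so look for a ratio in which constants cancel.

the same everywhere: X 0.1 mol%
- violet: Z 0.16 M; E 90 µM; run made earlier
- green: Z 0.11 M; E 90 µM; run made earlier
- blue: Z 0.24 M; E 90 µM; run made earlier
- amber: Z 0.16 M; E 45 µM; run made earlier
- eta: Z 0.16 M; E 90 µM; a single well-mixed tank run continuously and read at steady state, 40.0 min in it on average
- delta: Z 0.16 M (fed, over 8.00 min); E 90 µM; all but Z at the start; Z goes in evenly over 8.00 min, the run ends at 8.0 min; time 8.0 min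
- beta: Z 0.16 M; E 90 µM; a single well-mixed tank run continuously and read at steady state, 8.0 min in it on average
- epsilon: Z 0.16 M; E 90 µM; everything together in a closed stirred flask, run for 8.0 min; time 8.0 min

| run | time / min | G / % |
|---|---|---|
| violet | 0.667 | 9.3 |
| violet | 1.33 | 14.4 |
| violet | 2.00 | 19.0 |
| violet | 3.00 | 24.0 |
| violet | 4.00 | 27.9 |
| violet | 5.00 | 31.3 |
| green | 0.500 | 3.6 |
| green | 0.833 | 5.5 |
| green | 1.33 | 5.8 |
| green | 2.00 | 9.4 |
| green | 3.00 | 11.1 |
| green | 4.00 | 12.9 |
| green | 6.00 | 15.2 |
| blue | 1.00 | 21.2 |
| blue | 2.00 | 31.9 |
| blue | 3.00 | 37.6 |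
| blue | 4.00 | 42.8 |
| blue | 5.00 | 46.1 |
| blue | 6.00 | 48.7 |
| amber | 1.33 | 20.1 |
| amber | 2.50 | 30.1 |
| amber | 4.00 | 37.4 |
| amber | 5.00 | 39.9 |
| amber | 6.00 | 43.3 |

(readings scatter by 0.5 percentage points)

- the stated concentrations are those of everything mixed, before any reaction; amounts are the same in each set-up
- the feed brings no volume worth counting
- the earlier runs were made in a closed, stirred flask

- the set-up with the highest amount of G at the outlet or at the end, in percent of the Z put in ("none" if the first two lie within 2 percentage points) (eta / delta / beta / epsilon / none)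
- amount of G at the outlet or at the end, in percent of the Z put in, eta
- amount of G at the outlet or at the end, in percent of the Z put in, delta
- amount of G at the outlet or at the end, in percent of the Z put in, beta
- amount of G at the outlet or at the end, in percent of the Z put in, epsilon

At 4.00 min, halving E lifts G from 27.9% in violet to 37.4% in amber, which reads as E removing X. My reckoning supposes that E takes X quickly, one for one. The rate of loss of E divided by the rate of loss of X is then one, and time drops out. In the violet recipe E is the limiting reagent of this poisoning, so its outcome is a ratio of charges: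

φ = E charged / X charged = 90 µM / 160 µM = 0.562

φ is the poison share, the fraction of charged X that E takes out of work. Eta, delta, beta and epsilon each have this φ, which on this reckoning leaves 70.0 µM of X once E is used up, so φ does not rank them.

Now test it on the runs. Green has φ = 0.818 and reaches 15.2% at 6.00 min. Blue has φ = 0.375, higher than amber's 0.281, yet at that time blue holds 48.7% against 43.3%. One number is therefore not enough: blue and amber differ in Z as well as in E, and the X left on this reckoning, 150 µM in blue against 115 µM in amber, stands in the same order as their G.

The forecast gives 56% for eta, 24% for delta, 30% for beta and 39.5% for epsilon, and names eta: “The long residence time wins.”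

The flask gives 43.0% in eta, 18.2% in delta, 28.4% in beta and 37.6% in epsilon, so eta leads.

    Z ⇌ J (K = 0.890, k = 0.110 min⁻¹)
    Z + X → X + G (k = 1900 M⁻¹ min⁻¹)
    X + J → X + D (k = 830 M⁻¹ min⁻¹)
    X + E → Q (k = 98000 M⁻¹ min⁻¹)
    2 X → L (k = 1400 M⁻¹ min⁻¹)

In epsilon, the half-life of X by the step X + E → Q alone, the other concentrations as charged, is 0.079 min, far shorter than the 2.3 min half-life of Z by the step Z + X → X + G alone, the others held at their charge. In epsilon Q, the poisoned X, stands at 56.2% of the X charged at 4.00 min and the same at 8.00 min, which matches φ. A neighbour of delta with 0.06 mol% of X has φ = 0.938, holds Q at 93.4%, and ends at 2.58% G.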